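The route rests on the C13–C16 bond of the spiro-dihydrofuran (labdane numbering). C13 is at once the α-carbon of the C12 ketone in the furanone ring (O9, C9, C11, C12, C13) and C3 of the dihydrofuran ring (C13, C14, C15, O, C16). That ring is therefore the 1,5-electrocyclisation product of a carbonyl ylide whose carbanion is the extended C12 enolate, and the ylide is the ring-opened form of a vinyl oxirane. Marrubiin supplies all six decalin stereocentres; its furan is cut back and rebuilt as a γ,δ-epoxy enone. Pyrolysis of this oxirane closes the ring, sets quaternary C13 and delivers the enol ether without reagents.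

Key step: step 9

Assumption: (+)-marrubiin, the bulk diterpene of white horehound, is taken as a commercially available chiral-pool terpene. Atoms carry labdane numbers (C1–C20); O9 is the oxygen on C9 and O12 the ketone oxygen.

Step 1
Reactants: 1 (+)-marrubiin
Product: 2 marrubenol (15,16-epoxylabda-13(16),14-diene-6β,9α,19-triol)
Conditions: LiAlH4, THF, 0 → 65 °C
Reagents that add atoms: none
Why: LiAlH4 reduction of the hindered 19,6β-lactone should give the 6β,19-diol without touching any stereocentre, the furan or the tertiary 9-hydroxyl.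

Step 2
Reactants: 2 marrubenol
Product: 3 6β,19-O-(di-tert-butylsilanediyl)marrubenol
Conditions: t-Bu2Si(OTf)2, 2,6-lutidine, CH2Cl2, 0 °C
Reagents that add atoms: di-tert-butylsilyl bis(trifluoromethanesulfonate), CC(C)(C)[Si](OS(=O)(=O)C(F)(F)F)(OS(=O)(=O)C(F)(F)F)C(C)(C)C
Why: Silylene protection of a diol; the 6β-hydroxyl and the 19-hydroxymethyl are held syn-diaxial (the pair that formed the lactone), so the ditriflate should bridge them as a seven-membered dioxasilepane and leave the hindered tertiary 9-hydroxyl free.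

Step 3
Reactants: 3 6β,19-O-(di-tert-butylsilanediyl)marrubenol
Product: 5 silylene-protected 14,15,16-trinorlabdan-13,9α-olide (spiro γ-lactone), via hydroxy acid 4 (not isolated)
Conditions: RuCl3·3H2O (cat.), NaIO4, CCl4/MeCN/H2O, 23 °C; then TsOH (cat.), CH2Cl2, 23 °C
Reagents that add atoms: sodium periodate, [Na+].[O-]I(=O)(=O)=O
Why: Ruthenium tetroxide degradation of the 3-alkylfuran should excise C14–C16 and leave C13 as a carboxylic acid, which lactonises onto the tertiary 9-hydroxyl; no stereocentre is involved.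

Step 4
Reactants: 5 silylene-protected spiro γ-lactone
Product: 6 12-hydroxy spiro γ-lactone (both C12 epimers)
Conditions: KN(SiMe3)2, THF, −78 °C; then 2-(phenylsulfonyl)-3-phenyloxaziridine, −78 °C
Reagents that add atoms: 2-(phenylsulfonyl)-3-phenyloxaziridine, O=S(=O)(c1ccccc1)N1OC1c1ccccc1
Why: Davis enolate hydroxylation; only C12 carries acidic hydrogens, and the C12 configuration is immaterial because C12 becomes a ketone in step 6.

Step 5
Reactants: 6 12-hydroxy spiro γ-lactone
Product: 8 silylene-protected 9α,13-epoxy-14,15,16-trinorlabdan-12-ol (C12 epimers), via lactol 7 (not isolated)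
Conditions: i-Bu2AlH, CH2Cl2, −78 °C; then Et3SiH, BF3·OEt2, −78 → −20 °C
Reagents that add atoms: none
Why: Reductive deoxygenation of a lactone to a cyclic ether (partial reduction to the lactol, then ionic hydrogenation of the oxocarbenium ion) should turn the C13 carbonyl into CH2 and keep the C12 hydroxyl.

Step 6
Reactants: 8 silylene-protected 9α,13-epoxy-14,15,16-trinorlabdan-12-ol
Product: 9 silylene-protected 9α,13-epoxy-14,15,16-trinorlabdan-12-one (spiro tetrahydrofuran-3-one)
Conditions: Dess–Martin periodinane, NaHCO3, CH2Cl2, 23 °C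
Reagents that add atoms: none
Why: Dess–Martin oxidation of the secondary C12 alcohol should give the furanone under buffered conditions that leave the silylene and the spiro ether intact.

Step 7
Reactants: 10 (S)-glycidol
Product: 11 (R)-oxirane-2-carbaldehyde
Conditions: Dess–Martin periodinane, NaHCO3, CH2Cl2, 0 °C; filtered solution used at once
Reagents that add atoms: none
Why: Dess–Martin oxidation of the primary alcohol should give the epoxy aldehyde without opening the oxirane; its stereocentre is carried along unchanged and is erased in step 9.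

Step 8
Reactants: 9 spiro tetrahydrofuran-3-one; 11 (R)-oxirane-2-carbaldehyde
Product: 14 (Z)-γ,δ-epoxy enone [C13=C14 exocyclic to the furanone; oxirane at C15–C16], via aldolate 12 (not isolated), via mesylate 13 (not isolated)
Conditions: LiN(i-Pr)2, THF, −78 °C; 11; then MsCl, −78 → 0 °C; DBU, 23 °C
Reagents that add atoms: none
Why: Directed aldol condensation; the kinetic enolate should form at C13 (oxygen-activated and open, whereas C11 is neopentyl), add to the aldehyde, and after mesylation eliminate by E1cB through the acidic C13–H to the 2-alkylidene-3-furanone.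

Step 9
Reactants: 14 (Z)-γ,δ-epoxy enone
Product: 16 6,19-O-silylene-protected target, via carbonyl ylide 15 (not isolated)
Conditions: flash vacuum pyrolysis, base-washed quartz tube, 450 °C, 0.01 mbar, trap at −78 °C
Reagents that add atoms: none
Why: Thermal conrotatory cleavage of the oxirane C15–C16 bond gives carbonyl ylide 15, whose carbanion is delocalised as the dienolate C15=C14–C13=C12–O− and whose cationic end is the CH2=O+ unit, and disrotatory 6π closure between C16 and C13 gives the 2,3-dihydrofuran. The closest known reaction type is the vinyl oxirane to 2,3-dihydrofuran rearrangement of γ,δ-epoxy-α,β-unsaturated carbonyl compounds under flash pyrolysis. The one ring formed closes by 1,5-dipolar electrocyclisation (formally 5-endo), so neither Baldwin constraints nor the E/Z geometry of 14 matter, because oxirane, ylide rotamers and the strained 1,3-dioxepine from O12–C16 closure interconvert while the dihydrofuran is the sink. The step needs C–C rather than C–O cleavage of the oxirane, which the push–pull stabilisation of 15 by the C12 carbonyl should secure. C13 is the only new stereocentre and is set by the face of the planar enolate terminus onto which C16 rotates, the required face being the one flanked by the C8 methyl group. As the furanone ring lies in the plane bisecting C8–C9–C10, the two faces differ only in C17H3 versus the C1 methylene, so at best a modest bias is expected and the 13-epimer has to be removed by chromatography.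

Step 10
Reactants: 16 6,19-O-silylene-protected target
Product: 17 target, (13R)-6β,19-dihydroxy-9α,13;15,16-diepoxylabd-14-en-12-one
Conditions: Bu4NF, AcOH, THF, 0 → 23 °C
Reagents that add atoms: none
Why: Buffered fluoride cleavage of the silylene should free the 6β- and 19-hydroxyls while the enol ether, the ketone and the non-enolisable quaternary C13 stay untouched.

Compound list
1 | (+)-marrubiin, 9α-hydroxy-15,16-epoxylabda-13(16),14-dien-19,6β-olide | C[C@@H]1C[C@H]2OC(=O)[C@@]3(C)CCC[C@]([C@@H]23)(C)[C@@]1(O)CCc1ccoc1 | starting material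
2 | marrubenol, 15,16-epoxylabda-13(16),14-diene-6β,9α,19-triol | C[C@@H]1C[C@@H](O)[C@H]2[C@@](C)(CO)CCC[C@]2(C)[C@@]1(O)CCc1ccoc1 | intermediate
3 | 6β,19-O-(di-tert-butylsilanediyl)marrubenol | C[C@@H]1C[C@H]2O[Si](C(C)(C)C)(C(C)(C)C)OC[C@@]3(C)CCC[C@]([C@@H]23)(C)[C@@]1(O)CCc1ccoc1 | intermediate
4 | silylene-protected 9α-hydroxy-14,15,16-trinorlabdan-13-oic acid | C[C@@H]1C[C@H]2O[Si](C(C)(C)C)(C(C)(C)C)OC[C@@]3(C)CCC[C@]([C@@H]23)(C)[C@@]1(O)CCC(=O)O | intermediate
5 | silylene-protected 14,15,16-trinorlabdan-13,9α-olide (spiro γ-lactone) | C[C@@H]1C[C@H]2O[Si](C(C)(C)C)(C(C)(C)C)OC[C@@]3(C)CCC[C@]([C@@H]23)(C)[C@@]12CCC(=O)O2 | intermediate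
6 | 12-hydroxy spiro γ-lactone, both C12 epimers | C[C@@H]1C[C@H]2O[Si](C(C)(C)C)(C(C)(C)C)OC[C@@]3(C)CCC[C@]([C@@H]23)(C)[C@@]12CC(O)C(=O)O2 | intermediate
7 | 12,13-dihydroxy-9α,13-epoxy lactol, epimers at C12 and C13 | C[C@@H]1C[C@H]2O[Si](C(C)(C)C)(C(C)(C)C)OC[C@@]3(C)CCC[C@]([C@@H]23)(C)[C@@]12CC(O)C(O)O2 | intermediate
8 | silylene-protected 9α,13-epoxy-14,15,16-trinorlabdan-12-ol, C12 epimers | C[C@@H]1C[C@H]2O[Si](C(C)(C)C)(C(C)(C)C)OC[C@@]3(C)CCC[C@]([C@@H]23)(C)[C@@]12CC(O)CO2 | intermediate
9 | silylene-protected 9α,13-epoxy-14,15,16-trinorlabdan-12-one (spiro tetrahydrofuran-3-one) | C[C@@H]1C[C@H]2O[Si](C(C)(C)C)(C(C)(C)C)OC[C@@]3(C)CCC[C@]([C@@H]23)(C)[C@@]12CC(=O)CO2 | intermediate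
10 | (S)-glycidol | OC[C@H]1CO1 | starting material
11 | (R)-oxirane-2-carbaldehyde | O=C[C@H]1CO1 | intermediate
12 | lithium alkoxide of the aldol adduct (C28H47LiO6Si), C13 and C14 epimers | C[C@@H]1C[C@H]2O[Si](C(C)(C)C)(C(C)(C)C)OC[C@@]3(C)CCC[C@]([C@@H]23)(C)[C@@]12CC(=O)C(C([O-])[C@H]3CO3)O2.[Li+] | intermediate
13 | C14 mesylate of the aldol adduct | C[C@@H]1C[C@H]2O[Si](C(C)(C)C)(C(C)(C)C)OC[C@@]3(C)CCC[C@]([C@@H]23)(C)[C@@]12CC(=O)C(C(OS(C)(=O)=O)[C@H]3CO3)O2 | intermediate
14 | (Z)-γ,δ-epoxy enone, 13-[(oxiran-2-yl)methylidene] furanone | C[C@@H]1C[C@H]2O[Si](C(C)(C)C)(C(C)(C)C)OC[C@@]3(C)CCC[C@]([C@@H]23)(C)[C@@]12CC(=O)/C(=C/[C@H]3CO3)O2 | intermediate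
15 | carbonyl ylide (oxocarbenium dienolate) | C[C@@H]1C[C@H]2O[Si](C(C)(C)C)(C(C)(C)C)OC[C@@]3(C)CCC[C@]([C@@H]23)(C)[C@@]12CC([O-])=C(C=C[O+]=C)O2 | intermediate
16 | 6,19-O-(di-tert-butylsilanediyl) derivative of the target | C[C@@H]1C[C@H]2O[Si](C(C)(C)C)(C(C)(C)C)OC[C@@]3(C)CCC[C@]([C@@H]23)(C)[C@@]12CC(=O)[C@]1(C=COC1)O2 | intermediate
17 | (13R)-6β,19-dihydroxy-9α,13;15,16-diepoxylabd-14-en-12-one | C[C@@H]1C[C@@H](O)[C@H]2[C@@](C)(CO)CCC[C@]2(C)[C@@]12CC(=O)[C@]1(C=COC1)O2 | target

Total step count: 10. Longest linear sequence: 9 steps (steps 1 to 6 and 8 to 10; step 7 prepares the aldehyde).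

Steps most likely to fail

Step 9 (key step). At the pyrolysis temperature, homolysis of the oxirane C15–O bond can compete with ylide formation, since the resulting allyl radical is captodatively stabilised at C13. This would drain material into the isomeric 2,5-dihydrofuran spiroketal and open enals. The heavy substrate may also decompose while it is volatilised, and the closure has at best weak facial discrimination at C13. The fallback sets out from 9 and comes back at 16. It sets C13 by relay from a temporary C12 carbinol through a silicon tether and still closes a ring by the C13–C16 bond. Furanone 9 is condensed with ethyl glyoxylate (LiN(i-Pr)2; then MsCl, DBU) to the ene-dione ester F1. Reduction of the C12 ketone with (S)-Me-CBS oxazaborolidine (C18H20BNO) and catecholborane should give the (12R)-allylic alcohol F2 under reagent control. (Bromomethyl)chlorodimethylsilane and imidazole then give the bromomethylsilyl ether F3. Bu3SnH and AIBN (benzene, 80 °C) start a 5-exo radical cyclisation (Nishiyama–Stork) onto C13, the β-carbon of the β-alkoxyacrylate. The cis-fused oxasilolane F4 can only form with C16 syn to O12, which is the required C13 configuration. Tamao–Fleming oxidation (KF, KHCO3, H2O2) frees the C16 hydroxyl, which lactonises onto the ester to give the spiro-lactone alcohol F5. Silylation (Me3SiCl, imidazole) gives the silyl ether F6 and i-Bu2AlH reduction the lactol F7. Dehydration through the anomeric mesylate (MsCl, Et3N) gives the dihydrofuran silyl ether F8, methanolysis (K2CO3, MeOH) the C12 alcohol F9, and Dess–Martin oxidation then gives 16.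

Step 8. Deprotonation at C11 can be followed by β-elimination of O9, which opens the furanone ring. The aldolate oxygen can attack the neighbouring oxirane, and the sensitive epoxy aldehyde can oligomerise before the elimination. The fallback sets out from 9 and comes back at 14; it builds the oxirane last. Condensation of 9 with 2,2-dimethoxyacetaldehyde under reversible conditions (piperidine, AcOH, benzene, 80 °C) should give the enone acetal F10. Mild hydrolysis (wet silica gel, oxalic acid, CH2Cl2) should give the keto enal F11. Methylene transfer to the aldehyde with dimethylsulfonium methylide (trimethylsulfonium iodide, KN(SiMe3)2, THF, −20 °C; Corey–Chaykovsky epoxidation) should give 14 together with its oxirane epimer F12. Both converge on ylide 15 in step 9.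

Step 5. The Lewis acid can ionise the tertiary C9–O9 bond (elimination at the spiro centre) or strip the silylene during the ionic hydrogenation, and the lactol can be over-reduced to the open triol. The fallback sets out from 5 and comes back at 8, bypassing step 4 as well; it introduces the C12 oxygen by hydroboration. i-Bu2AlH reduction of lactone 5 should give the lactol F13. Dehydration through its mesylate (MsCl, Et3N, CH2Cl2) should give the cyclic enol ether F14. Hydroboration–oxidation (BH3·THF; then NaOH, H2O2) should give alcohol 8, boron adding to C12, the carbon β to the ring oxygen.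

Further compounds
F1 | step 9 | ene-dione ester, ethyl (Z)-2-(12-oxo-furanon-13-ylidene)acetate | C[C@@H]1C[C@H]2O[Si](C(C)(C)C)(C(C)(C)C)OC[C@@]3(C)CCC[C@]([C@@H]23)(C)[C@@]12CC(=O)/C(=C/C(=O)OCC)O2
F2 | step 9 | (12R)-allylic alcohol | C[C@@H]1C[C@H]2O[Si](C(C)(C)C)(C(C)(C)C)OC[C@@]3(C)CCC[C@]([C@@H]23)(C)[C@@]12C[C@@H](O)/C(=C/C(=O)OCC)O2
F3 | step 9 | (bromomethyl)dimethylsilyl ether of F2 | C[C@@H]1C[C@H]2O[Si](C(C)(C)C)(C(C)(C)C)OC[C@@]3(C)CCC[C@]([C@@H]23)(C)[C@@]12C[C@@H](O[Si](C)(C)CBr)/C(=C/C(=O)OCC)O2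
F4 | step 9 | cis-fused oxasilolane with C13 quaternary | C[C@@H]1C[C@H]2O[Si](C(C)(C)C)(C(C)(C)C)OC[C@@]3(C)CCC[C@]([C@@H]23)(C)[C@@]12C[C@H]3O[Si](C)(C)C[C@@]3(CC(=O)OCC)O2
F5 | step 9 | spiro-lactone alcohol (C16–O–C15 lactone, 12-OH) | C[C@@H]1C[C@H]2O[Si](C(C)(C)C)(C(C)(C)C)OC[C@@]3(C)CCC[C@]([C@@H]23)(C)[C@@]12C[C@@H](O)[C@]3(CC(=O)OC3)O2
F6 | step 9 | 12-O-trimethylsilyl ether of F5 | C[C@@H]1C[C@H]2O[Si](C(C)(C)C)(C(C)(C)C)OC[C@@]3(C)CCC[C@]([C@@H]23)(C)[C@@]12C[C@@H](O[Si](C)(C)C)[C@]3(CC(=O)OC3)O2
F7 | step 9 | lactol at C15 (anomers) | C[C@@H]1C[C@H]2O[Si](C(C)(C)C)(C(C)(C)C)OC[C@@]3(C)CCC[C@]([C@@H]23)(C)[C@@]12C[C@@H](O[Si](C)(C)C)[C@]3(CC(O)OC3)O2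
F8 | step 9 | dihydrofuran 12-O-trimethylsilyl ether | C[C@@H]1C[C@H]2O[Si](C(C)(C)C)(C(C)(C)C)OC[C@@]3(C)CCC[C@]([C@@H]23)(C)[C@@]12C[C@@H](O[Si](C)(C)C)[C@]3(C=COC3)O2
F9 | step 9 | dihydrofuran C12 alcohol | C[C@@H]1C[C@H]2O[Si](C(C)(C)C)(C(C)(C)C)OC[C@@]3(C)CCC[C@]([C@@H]23)(C)[C@@]12C[C@@H](O)[C@]3(C=COC3)O2
F10 | step 8 | enone dimethyl acetal | C[C@@H]1C[C@H]2O[Si](C(C)(C)C)(C(C)(C)C)OC[C@@]3(C)CCC[C@]([C@@H]23)(C)[C@@]12CC(=O)/C(=C/C(OC)OC)O2
F11 | step 8 | keto enal | C[C@@H]1C[C@H]2O[Si](C(C)(C)C)(C(C)(C)C)OC[C@@]3(C)CCC[C@]([C@@H]23)(C)[C@@]12CC(=O)/C(=C/C=O)O2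
F12 | step 8 | oxirane epimer of 14 | C[C@@H]1C[C@H]2O[Si](C(C)(C)C)(C(C)(C)C)OC[C@@]3(C)CCC[C@]([C@@H]23)(C)[C@@]12CC(=O)/C(=C/[C@@H]3CO3)O2
F13 | step 5 | lactol of 5 (anomers) | C[C@@H]1C[C@H]2O[Si](C(C)(C)C)(C(C)(C)C)OC[C@@]3(C)CCC[C@]([C@@H]23)(C)[C@@]12CCC(O)O2
F14 | step 5 | cyclic enol ether (9α,13-epoxy-12-ene) | C[C@@H]1C[C@H]2O[Si](C(C)(C)C)(C(C)(C)C)OC[C@@]3(C)CCC[C@]([C@@H]23)(C)[C@@]12CC=CO2
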